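**Retrosynthetic overview**

1. The 2S target is reached from its tris-silyl ether by fluoride; the last step only unmasks three phenols.
2. Ring C is opened at two bonds at once, C4–C4a and O1–C2, giving an aryl cinnamate in which O1 carries the C2–C3–C4 chain as an ester. In the forward direction the acyl group shifts from O1 to C4a (photo-Fries), and the freed O1 then adds to C2 (catalyst-controlled oxa-Michael) in the same flask.
3. Enabling feature: in ring C the ketone carbon C4 and the ether oxygen O1 sit on the neighbouring ring A carbons C4a and C8a (an ortho-hydroxyaryl ketone), and O1 is 1,3 to the C4 carbonyl through C2–C3 (a β-aryloxy ketone). C4a is the only unsubstituted ring A carbon ortho to O1, since C8 carries the prenyl group.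
4. The ester comes from a ring A phenol and a ring B cinnamic acid. Ring A is made from phloroglucinol, with the prenyl group put next to O1 by Claisen rearrangement of an O-(1,1-dimethylallyl) ether. Ring B is made from 4-hydroxy-2-methoxybenzaldehyde, with the 1,1-dimethylallyl group put in by Claisen rearrangement of the O-prenyl ether, followed by Knoevenagel–Doebner condensation.
5. Ring order: rings A and B are bought as benzene rings; ring C is the only ring formed, and it is formed last.

Key step: step 10

Assumption: the quinidine-derived amine–thiourea is taken to be the pseudoenantiomer that delivers the 2S flavanone; if the sense of induction is the reverse, the quinine-derived catalyst is used under the same conditions.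

**Route**

Step 1
Reactants: 1 phloroglucinol (benzene-1,3,5-triol)
Product: 2 3,5-bis(triisopropylsilyloxy)phenol
Conditions: TIPSCl (2.0 equiv), imidazole, DMF, 0 °C to rt
Reagents that add atoms: triisopropylsilyl chloride (TIPSCl), CC(C)[Si](Cl)(C(C)C)C(C)C
Why: Phenol silylation, which with two equivalents of silyl chloride should give the symmetric bis-silyl ether as the main part of a statistical mixture (mono- and tris-silyl material being recyclable) and leaves one phenol whose two ortho carbons are equivalent.

Step 2
Reactants: 2 3,5-bis(triisopropylsilyloxy)phenol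
Product: 3 1-(2-methylbut-3-yn-2-yloxy)-3,5-bis(triisopropylsilyloxy)benzene
Conditions: 3-chloro-3-methylbut-1-yne, DBU, CuCl2 (1 mol%), MeCN, 0 °C
Reagents that add atoms: 3-chloro-3-methylbut-1-yne, C#CC(C)(C)Cl
Why: Copper-catalysed O-alkylation of a phenol with a tertiary propargylic chloride (aryl 1,1-dimethylpropargyl ether synthesis), which should alkylate oxygen and not carbon.

Step 3
Reactants: 3 1-(2-methylbut-3-yn-2-yloxy)-3,5-bis(triisopropylsilyloxy)benzene
Product: 4 1-(2-methylbut-3-en-2-yloxy)-3,5-bis(triisopropylsilyloxy)benzene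
Conditions: H2 (1 atm), Pd on CaCO3 poisoned with Pb(OAc)2, quinoline, EtOAc, rt
Reagents that add atoms: none
Why: Lindlar semi-hydrogenation of the terminal alkyne should stop at the alkene on the poisoned catalyst, and the aryl silyl ethers are inert.

Step 4
Reactants: 4 1-(2-methylbut-3-en-2-yloxy)-3,5-bis(triisopropylsilyloxy)benzene
Product: 5 2-(3-methylbut-2-en-1-yl)-3,5-bis(triisopropylsilyloxy)phenol
Conditions: PhMe, 110 °C
Reagents that add atoms: none
Why: Aromatic Claisen rearrangement ([3,3] shift) of the aryl 1,1-dimethylallyl ether delivers the allyl terminus to either of the two equivalent ortho carbons, so the prenyl group ends up next to the one free phenol, the oxygen that becomes O1.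

Step 5
Reactants: 6 4-hydroxy-2-methoxybenzaldehyde
Product: 7 2-methoxy-4-(3-methylbut-2-en-1-yloxy)benzaldehyde
Conditions: prenyl bromide, K2CO3, DMF, rt
Reagents that add atoms: prenyl bromide (1-bromo-3-methylbut-2-ene), CC(C)=CCBr
Why: Williamson ether synthesis on the acidic para-formyl phenoxide.

Step 6
Reactants: 7 2-methoxy-4-(3-methylbut-2-en-1-yloxy)benzaldehyde
Product: 8 4-hydroxy-2-methoxy-5-(2-methylbut-3-en-2-yl)benzaldehyde
Conditions: EtOH/H2O (4:1), 130 °C, sealed tube
Reagents that add atoms: none
Why: Water-accelerated aromatic Claisen rearrangement, in which the allyl group inverts to give the 1,1-dimethylallyl group at C5, the ortho carbon not flanked by the methoxy group, as in closely related para-acyl aryl prenyl ethers.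

Step 7
Reactants: 8 4-hydroxy-2-methoxy-5-(2-methylbut-3-en-2-yl)benzaldehyde
Product: 10 (E)-3-[4-hydroxy-2-methoxy-5-(2-methylbut-3-en-2-yl)phenyl]prop-2-enoic acid, via benzylidenemalonic acid 9 (not isolated)
Conditions: malonic acid, pyridine, piperidine (cat.), 80 °C
Reagents that add atoms: malonic acid, OC(=O)CC(=O)O
Why: Knoevenagel–Doebner condensation, in which decarboxylation of the arylidenemalonic acid should give the E cinnamic acid while the temperature stays below that of a second decarboxylation.

Step 8
Reactants: 10 (E)-3-[4-hydroxy-2-methoxy-5-(2-methylbut-3-en-2-yl)phenyl]prop-2-enoic acid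
Product: 12 (E)-3-[4-(tert-butyldimethylsilyloxy)-2-methoxy-5-(2-methylbut-3-en-2-yl)phenyl]prop-2-enoic acid, via silyl ester 11 (not isolated)
Conditions: TBSCl (2.5 equiv), imidazole, DMAP (cat.), DMF, 40 °C; then AcOH/THF/H2O, rt
Reagents that add atoms: tert-butyldimethylsilyl chloride (TBSCl), CC(C)(C)[Si](C)(C)Cl
Why: Silylation of phenol and acid followed by selective hydrolysis of the far more labile silyl ester, which leaves the hindered aryl silyl ether that keeps ring B from acting as a para-quinone-methide donor in the key step.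

Step 9
Reactants: 5 2-(3-methylbut-2-en-1-yl)-3,5-bis(triisopropylsilyloxy)phenol; 12 (E)-3-[4-(tert-butyldimethylsilyloxy)-2-methoxy-5-(2-methylbut-3-en-2-yl)phenyl]prop-2-enoic acid
Product: 13 2-(3-methylbut-2-en-1-yl)-3,5-bis(triisopropylsilyloxy)phenyl (E)-3-[4-(tert-butyldimethylsilyloxy)-2-methoxy-5-(2-methylbut-3-en-2-yl)phenyl]prop-2-enoate
Conditions: DCC, DMAP (cat.), CH2Cl2, 0 °C to rt
Reagents that add atoms: none
Why: Steglich esterification of the phenol through the acylpyridinium builds the O1–C4 ester tether that the key step converts into the C4–C4a bond.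

Step 10
Reactants: 13 2-(3-methylbut-2-en-1-yl)-3,5-bis(triisopropylsilyloxy)phenyl (E)-3-[4-(tert-butyldimethylsilyloxy)-2-methoxy-5-(2-methylbut-3-en-2-yl)phenyl]prop-2-enoate
Product: 15 (2S)-2-[4-(tert-butyldimethylsilyloxy)-2-methoxy-5-(2-methylbut-3-en-2-yl)phenyl]-8-(3-methylbut-2-en-1-yl)-5,7-bis(triisopropylsilyloxy)chroman-4-one, via 2'-hydroxychalcone 14 (not isolated)
Conditions: hν (medium-pressure Hg lamp, Pyrex filter), degassed PhMe (about 5 mM), 10 °C; then, without work-up and in the dark, quinidine-derived 9-amino-9-deoxy-epi thiourea bearing a 3,5-bis(trifluoromethyl)phenyl group (10 mol%), −20 °C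
Reagents that add atoms: none
Why: Proposed new method: excitation of the aryl ester homolyses the ArO–C(O) bond and the caged phenoxyl/acyl radical pair recombines at the free ortho carbon (photo-Fries rearrangement, forming C4–C4a) to give after enolization 2'-hydroxychalcone 14, whose single free phenol oxygen O1 then adds to the enone β-carbon C2 under the bifunctional amine–thiourea. The closest known reaction types are the photo-Fries rearrangement of aryl cinnamates to 2'-hydroxychalcones and the cinchona amine–thiourea-catalysed enantioselective intramolecular oxa-Michael cyclization of 2'-hydroxychalcones and their α-alkoxycarbonyl analogues to flavanones; their relay in one flask on an α-unactivated chalcone with a fully substituted ring A is the new element. Ring C closes by 6-endo-trig oxa-Michael (conjugate) addition. The C2 stereocenter is set by the catalyst, whose thiourea hydrogen-bonds the C4 carbonyl while the quinuclidine deprotonates O1 and delivers it to one face of the enone, which should give the 2S configuration. The step needs ortho over para acyl migration, which the nearness of the acyl radical to O1 in the solvent cage and the two triisopropylsilyloxy groups flanking the para carbon should secure (a para ketone has no ortho hydroxyl, cannot cyclize and is separated), and it needs closure through O1 only, which is certain because the oxygens that become O5 and O7 stay silylated. Racemic background closure should be held back by irradiating in a non-polar solvent without base and adding the catalyst only in the dark at low temperature.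

Step 11
Reactants: 15 (2S)-2-[4-(tert-butyldimethylsilyloxy)-2-methoxy-5-(2-methylbut-3-en-2-yl)phenyl]-8-(3-methylbut-2-en-1-yl)-5,7-bis(triisopropylsilyloxy)chroman-4-one
Product: 16 (2S)-5,7-dihydroxy-2-[4-hydroxy-2-methoxy-5-(2-methylbut-3-en-2-yl)phenyl]-8-(3-methylbut-2-en-1-yl)chroman-4-one (CNP0308136.1)
Conditions: TBAF (3.3 equiv), AcOH (4 equiv), THF, 0 °C to rt
Reagents that add atoms: none
Why: Fluoride cleavage of the three aryl silyl ethers, buffered with AcOH so that phenoxide levels stay low and the base-triggered retro-oxa-Michael opening that would racemize C2 should not set in, while the prenyl and 1,1-dimethylallyl groups are untouched.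

**Compound list**

1 | phloroglucinol (benzene-1,3,5-triol) | Oc1cc(O)cc(O)c1 | starting material
2 | 3,5-bis(triisopropylsilyloxy)phenol | Oc1cc(O[Si](C(C)C)(C(C)C)C(C)C)cc(O[Si](C(C)C)(C(C)C)C(C)C)c1 | intermediate
3 | 1-(2-methylbut-3-yn-2-yloxy)-3,5-bis(triisopropylsilyloxy)benzene | C#CC(C)(C)Oc1cc(O[Si](C(C)C)(C(C)C)C(C)C)cc(O[Si](C(C)C)(C(C)C)C(C)C)c1 | intermediate
4 | 1-(2-methylbut-3-en-2-yloxy)-3,5-bis(triisopropylsilyloxy)benzene | C=CC(C)(C)Oc1cc(O[Si](C(C)C)(C(C)C)C(C)C)cc(O[Si](C(C)C)(C(C)C)C(C)C)c1 | intermediate
5 | 2-(3-methylbut-2-en-1-yl)-3,5-bis(triisopropylsilyloxy)phenol | CC(C)=CCc1c(O)cc(O[Si](C(C)C)(C(C)C)C(C)C)cc1O[Si](C(C)C)(C(C)C)C(C)C | intermediate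
6 | 4-hydroxy-2-methoxybenzaldehyde | COc1cc(O)ccc1C=O | starting material
7 | 2-methoxy-4-(3-methylbut-2-en-1-yloxy)benzaldehyde | COc1cc(OCC=C(C)C)ccc1C=O | intermediate
8 | 4-hydroxy-2-methoxy-5-(2-methylbut-3-en-2-yl)benzaldehyde | C=CC(C)(C)c1cc(C=O)c(OC)cc1O | intermediate
9 | 2-[4-hydroxy-2-methoxy-5-(2-methylbut-3-en-2-yl)benzylidene]malonic acid (not isolated) | C=CC(C)(C)c1cc(C=C(C(=O)O)C(=O)O)c(OC)cc1O | intermediate
10 | (E)-3-[4-hydroxy-2-methoxy-5-(2-methylbut-3-en-2-yl)phenyl]prop-2-enoic acid | C=CC(C)(C)c1cc(/C=C/C(=O)O)c(OC)cc1O | intermediate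
11 | tert-butyldimethylsilyl (E)-3-[4-(tert-butyldimethylsilyloxy)-2-methoxy-5-(2-methylbut-3-en-2-yl)phenyl]prop-2-enoate (not isolated) | C=CC(C)(C)c1cc(/C=C/C(=O)O[Si](C)(C)C(C)(C)C)c(OC)cc1O[Si](C)(C)C(C)(C)C | intermediate
12 | (E)-3-[4-(tert-butyldimethylsilyloxy)-2-methoxy-5-(2-methylbut-3-en-2-yl)phenyl]prop-2-enoic acid | C=CC(C)(C)c1cc(/C=C/C(=O)O)c(OC)cc1O[Si](C)(C)C(C)(C)C | intermediate
13 | 2-(3-methylbut-2-en-1-yl)-3,5-bis(triisopropylsilyloxy)phenyl (E)-3-[4-(tert-butyldimethylsilyloxy)-2-methoxy-5-(2-methylbut-3-en-2-yl)phenyl]prop-2-enoate | C=CC(C)(C)c1cc(/C=C/C(=O)Oc2cc(O[Si](C(C)C)(C(C)C)C(C)C)cc(O[Si](C(C)C)(C(C)C)C(C)C)c2CC=C(C)C)c(OC)cc1O[Si](C)(C)C(C)(C)C | intermediate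
14 | (E)-1-[2-hydroxy-3-(3-methylbut-2-en-1-yl)-4,6-bis(triisopropylsilyloxy)phenyl]-3-[4-(tert-butyldimethylsilyloxy)-2-methoxy-5-(2-methylbut-3-en-2-yl)phenyl]prop-2-en-1-one (not isolated) | C=CC(C)(C)c1cc(/C=C/C(=O)c2c(O)c(CC=C(C)C)c(O[Si](C(C)C)(C(C)C)C(C)C)cc2O[Si](C(C)C)(C(C)C)C(C)C)c(OC)cc1O[Si](C)(C)C(C)(C)C | intermediate
15 | (2S)-2-[4-(tert-butyldimethylsilyloxy)-2-methoxy-5-(2-methylbut-3-en-2-yl)phenyl]-8-(3-methylbut-2-en-1-yl)-5,7-bis(triisopropylsilyloxy)chroman-4-one | C=CC(C)(C)c1cc([C@@H]2CC(=O)c3c(O[Si](C(C)C)(C(C)C)C(C)C)cc(O[Si](C(C)C)(C(C)C)C(C)C)c(CC=C(C)C)c3O2)c(OC)cc1O[Si](C)(C)C(C)(C)C | intermediate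
16 | (2S)-5,7-dihydroxy-2-[4-hydroxy-2-methoxy-5-(2-methylbut-3-en-2-yl)phenyl]-8-(3-methylbut-2-en-1-yl)chroman-4-one | C=CC(C)(C)c1cc([C@@H]2CC(=O)c3c(O)cc(O)c(CC=C(C)C)c3O2)c(OC)cc1O | target

**Step count and risks**

Total steps: 11. Longest linear sequence: 7 steps (steps 1–4, 9, 10, 11; the ring B branch, steps 5–8, 9, 10, 11, is equally long).

Steps most likely to fail:

1. Step 10 (proposed new method). What may go wrong: acyl recombination at the para carbon or escape from the solvent cage instead of ortho recombination; photochemical E/Z scrambling and uncatalysed, racemic ring closure during irradiation; and weak facial discrimination on an enone that has no α-activating group. Fallback, known chemistry only: setting out from 13, the photo-Fries rearrangement is run on its own without catalyst and chalcone 14 is isolated. Chalcone 14 is then closed without stereocontrol (NaOAc, EtOH, reflux) to the racemic flavanone rac-2-[4-(tert-butyldimethylsilyloxy)-2-methoxy-5-(2-methylbut-3-en-2-yl)phenyl]-8-(3-methylbut-2-en-1-yl)-5,7-bis(triisopropylsilyloxy)chroman-4-one F1. F1 is resolved kinetically by Noyori-type asymmetric transfer hydrogenation (RuCl(p-cymene)(TsDPEN), ligand enantiomer chosen so that the 2R ketone reacts faster, HCO2H/Et3N, rt). This should reduce the 2R ketone to the cis alcohol (2R,4R)-2-[4-(tert-butyldimethylsilyloxy)-2-methoxy-5-(2-methylbut-3-en-2-yl)phenyl]-8-(3-methylbut-2-en-1-yl)-5,7-bis(triisopropylsilyloxy)chroman-4-ol F2 and leave the 2S ketone; chromatography returns the route at 15.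

2. Step 6. What may go wrong: cleavage of the allyl–oxygen bond with loss of the C5 unit, and further cyclization of the ortho-(1,1-dimethylallyl)phenol onto its own alkene at the temperature the [3,3] shift needs. Fallback: setting out from 6, electrophilic bromination (Br2, AcOH, rt) at the carbon ortho to the hydroxyl and para to the methoxyl gives 5-bromo-4-hydroxy-2-methoxybenzaldehyde F3. A ligand-controlled γ-selective Suzuki–Miyaura coupling of F3 with 3-methylbut-2-enylboronic acid pinacol ester (Pd(OAc)2, a biaryl phosphine ligand that directs allyl boronates to couple at the γ carbon, K3PO4, THF/H2O, 40 °C) installs the 1,1-dimethylallyl group directly and returns the route at 8.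

3. Step 4. What may go wrong: ionization of the tertiary allyl ether with loss of isoprene back to phenol 2, or a slow [3,3] shift next to the bulky silyloxy group. Fallback: setting out from 2, the sodium phenoxide is C-alkylated at the ortho carbon in a non-polar medium (NaH, PhMe, prenyl bromide, rt; ortho-selective C-allylation of an aryloxide). This gives 5 directly and returns the route there; this fallback makes no compound outside the compound list (F0).

Further compounds
F1 | step 10 | rac-2-[4-(tert-butyldimethylsilyloxy)-2-methoxy-5-(2-methylbut-3-en-2-yl)phenyl]-8-(3-methylbut-2-en-1-yl)-5,7-bis(triisopropylsilyloxy)chroman-4-one | C=CC(C)(C)c1cc(C2CC(=O)c3c(O[Si](C(C)C)(C(C)C)C(C)C)cc(O[Si](C(C)C)(C(C)C)C(C)C)c(CC=C(C)C)c3O2)c(OC)cc1O[Si](C)(C)C(C)(C)C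
F2 | step 10 | (2R,4R)-2-[4-(tert-butyldimethylsilyloxy)-2-methoxy-5-(2-methylbut-3-en-2-yl)phenyl]-8-(3-methylbut-2-en-1-yl)-5,7-bis(triisopropylsilyloxy)chroman-4-ol | C=CC(C)(C)c1cc([C@H]2C[C@@H](O)c3c(O[Si](C(C)C)(C(C)C)C(C)C)cc(O[Si](C(C)C)(C(C)C)C(C)C)c(CC=C(C)C)c3O2)c(OC)cc1O[Si](C)(C)C(C)(C)C
F3 | step 6 | 5-bromo-4-hydroxy-2-methoxybenzaldehyde | COc1cc(O)c(Br)cc1C=O
F0 | step 4 | none | none
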